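The numbers were drawn at random within sensible limits; what happens was integrated by code.

- We are asked which form holds most of the catalyst at 50 % conversion of the starting material, how large its share is, and how the rate of making product answers two changes of charge, so we want one quantity that gives both shares and rate.

starting material 1.0 M; coupling partner 1.00 M; free catalyst 5.0 mM; added ligand 7.6 mM

    starting material + free catalyst → catalyst intermediate A (k1 = 11 M⁻¹ s⁻¹)
    coupling partner + catalyst intermediate A → catalyst intermediate B (k2 = 34 M⁻¹ s⁻¹)
    catalyst intermediate B → free catalyst + product (k3 = 1.9 s⁻¹)
    free catalyst + added ligand ⇌ idle complex (K4 = 250 M⁻¹, k4 = 82 M⁻¹ s⁻¹)

* the form that holds most of the catalyst when 50 % of the starting material are converted (catalyst intermediate A / free catalyst / catalyst intermediate B / idle complex)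
* its share of the catalyst then
* factor on the rate of making product when 50 % of the starting material are converted if coupling partner is charged twice over
* factor on the rate when 50 % of the starting material are converted if free catalyst is charged at 1.0 mM instead

- At that conversion the starting material and the coupling partner, used one for one, stand at 0.500 M and 0.500 M, so, taking each wait as one over the rate per catalyst, a catalyst waits 0.182 s as free catalyst, 0.0588 s as catalyst intermediate A and 0.526 s as catalyst intermediate B.
- We take the idle complex in balance with free catalyst, so it holds the equilibrium constant times the free ligand as many times the free catalyst, which with the ligand as charged adds a side wait of 0.345 s and brings the sum of waits to 1.11 s.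
- That balance is fair, because at the pace of this sum we reckon 111 s to the conversion, far longer than the exchange time of the ligand step, both ways together, of 1.05 s.
- Waits in series work like time constants in a chain, and dividing one wait by the sum lets time drop out: a catalyst is found at each stop in proportion to its wait there, which puts 47.4 % at catalyst intermediate B.
- The weak link is the ligand taken as charged, because on that reckoning the idle complex holds 1.55 mM of it, leaving 6.05 mM; a further pass leaves 6.28 mM, a side wait of 0.285 s, and the round time, the sum of the waits at the stops of the working round and the side wait in the idle complex, of 1.05 s, so catalyst intermediate B holds 50.1 %.
- The rate of making product is the catalyst charged divided by the round time, so we reckon both factors from that; coupling partner charged twice over stands at 1.50 M, which cuts its wait to 0.0196 s and gives a factor of 1.04.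
- With 1.0 mM of free catalyst the idle complex takes less ligand, the side wait grows and the round time becomes 1.10 s, so we commit to a factor of 0.192.
- The forecast gives a factor of 1.04 for the coupling partner and 0.19 for the smaller charge, and it names catalyst intermediate B with 50 % (range 46 % to 54 %), on the ground that “the last step is the slowest”.
- The simulation gives catalyst intermediate B with 50.3 %, a factor of 1.04 for the coupling partner and 0.191 for the smaller charge.
- Within the round time of 1.05 s in the first flask, the wait of 0.526 s at catalyst intermediate B, the resting state, is longer than the 0.285 s in the idle complex, the 0.182 s as free catalyst and the 0.0588 s at catalyst intermediate A, and that flask's shares at 50 % conversion stand in that order at 50.3 %, 26.8 %, 17.3 % and 5.60 %. In the second flask, charged with 1.0 mM of free catalyst, the charge is 0.200 of the first while the reckoned round time is 1.10 s, and the rate stands at 0.191 of the first flask's.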